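Numbering: benzofuran numbers for the bicycle (O1, C2, C3, C3a to C7a); C1' is the side-chain CH(CH3) and C2' its CH2O.
Cuts, in retrosynthetic order: the tert-butyl mask of the acid, the C2'-O bond of the coumarate ester, the C5-vinyl bond, the ring bond C3-C2, and the ether bond O1-C2.
Enabling feature: in the dihydrofuran ring C3 is a bare benzylic CH2 and C2 is an ether CH that still holds one hydrogen. C3 can therefore be a carbene carbon ortho to O1 and C2 the OCH2 group of an open-chain aryl ether, and joining them is a 1,5 C-H functionalisation.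
Forward: the four-carbon chain is hung on the phenol oxygen, the ortho aldehyde becomes a tosylhydrazone, and the dihydrofuran ring (the only ring made) closes in step 4. The acrylate is then joined at C5, the coumarate at C2', and the acid is unmasked last.
Stereochemistry: C1' is bought with (S)-3-bromo-2-methylpropan-1-ol 1 and never reacts; C2 is set in step 4 by the chiral cobalt porphyrin; one E alkene comes from the Heck step and the other is bought.

Key step: step 4

Assumption: both mirror-image forms of [Co(3,5-DitBu-ChenPhyrin)] are accessible from the two antipodes of 2,2-dimethylcyclopropanecarboxamide, and step 4 means the form whose pocket favours the 2S product with 5.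
Remark: C1' keeps its geometry throughout; its label reads S in 1 and 2, R in 4 to 6 and S from 7 on, only because the CIP ranks of its neighbours change.

Step 1
Reactants: 1 (2S)-3-bromo-2-methylpropan-1-ol
Product: 2 [(2S)-3-bromo-2-methylpropoxy](tert-butyl)dimethylsilane
Conditions: TBSCl, imidazole, DMF, 0 °C to rt
Reagents that add atoms: tert-butyldimethylsilyl chloride (TBSCl), CC(C)(C)[Si](C)(C)Cl
Why: Silyl ether formation (substitution at silicon, with imidazole as base and silyl carrier) masks the hydroxyl so that it can neither close to an oxetane in step 2 nor trap the carbene in step 4, and the stereocentre takes no part.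

Step 2
Reactants: 2 [(2S)-3-bromo-2-methylpropoxy](tert-butyl)dimethylsilane; 3 5-bromo-2-hydroxybenzaldehyde
Product: 4 5-bromo-2-{[(2R)-3-(tert-butyldimethylsilyloxy)-2-methylpropyl]oxy}benzaldehyde
Conditions: K2CO3, DMF, 80 °C
Reagents that add atoms: none
Why: Williamson ether synthesis, in which the phenoxide of 3 displaces the primary bromide by SN2 at the carbon next to the stereocentre, a reaction that beta-branched bromides of the isobutyl type undergo routinely in warm DMF without touching C1'.

Step 3
Reactants: 4 5-bromo-2-{[(2R)-3-(tert-butyldimethylsilyloxy)-2-methylpropyl]oxy}benzaldehyde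
Product: 5 N'-[(E)-(5-bromo-2-{[(2R)-3-(tert-butyldimethylsilyloxy)-2-methylpropyl]oxy}phenyl)methylidene]-4-methylbenzenesulfonohydrazide
Conditions: TsNHNH2, MeOH, rt
Reagents that add atoms: p-toluenesulfonohydrazide (TsNHNH2), Cc1ccc(cc1)S(=O)(=O)NN
Why: Condensation of an aldehyde with a sulfonyl hydrazide should give the E-hydrazone under essentially neutral conditions that leave the silyl ether and the aryl bromide alone.

Step 4
Reactants: 5 N'-[(E)-(5-bromo-2-{[(2R)-3-(tert-butyldimethylsilyloxy)-2-methylpropyl]oxy}phenyl)methylidene]-4-methylbenzenesulfonohydrazide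
Product: 7 tert-butyl{(2S)-2-[(2S)-5-bromo-2,3-dihydro-1-benzofuran-2-yl]propoxy}dimethylsilane, via aryldiazomethane 6 (not isolated)
Conditions: [Co(3,5-DitBu-ChenPhyrin)] (5 mol %), Cs2CO3, 1,4-dioxane, 50 °C, N2 atmosphere
Reagents that add atoms: none
Why: Cs2CO3 deprotonates 5, the anion sheds p-toluenesulfinate (Bamford-Stevens fragmentation) and so feeds aryldiazomethane 6 slowly to the divalent cobalt metalloradical, which binds it, expels N2 and becomes a trivalent cobalt species whose unpaired electron sits on C3. That radical pulls a hydrogen from the O1-CH2 group through a six-membered transition state (1,5 hydrogen atom transfer), and the alpha-aryloxy radical born at C2 then attacks C3 and releases divalent cobalt, so the dihydrofuran ring closes by a 5-exo-tet homolytic substitution that makes C3-C2. The closest known reaction type is the enantioselective metalloradical C-H alkylation with diazo compounds generated in the flask from sulfonylhydrazones, which turns ortho-(alkylamino)aryl and open-chain substrates into 2-substituted indolines, pyrrolidines and tetrahydrofurans, backed by the dirhodium donor-carbene insertions of ortho-alkoxyaryl hydrazones that give 2,3-dihydrobenzofurans. C2 is the only new stereocentre and is controlled by the catalyst: the amide-walled chiral pocket orients the chain so that the pro-S hydrogen is removed and the short-lived radical recombines on that same face, with the fixed neighbouring centre C1' acting only as a matched or mismatched bias. The step needs site selectivity against the tertiary C1'-H (1,6 transfer, chroman) and the C2'-H bonds (1,7 transfer, tetrahydrobenzoxepine), and the substrate secures it through the favoured six-membered transfer geometry, the weakening of the O1-CH2 bonds by the oxygen lone pair and the bulk of the silyl group around C2'. Since the carbene carbon bears only the arene and one hydrogen no 1,2-hydride shift can drain it, the low standing concentration of 6 holds back azine and stilbene formation, and the aryl bromide and silyl ether are inert to the cobalt radical.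

Step 5
Reactants: 7 tert-butyl{(2S)-2-[(2S)-5-bromo-2,3-dihydro-1-benzofuran-2-yl]propoxy}dimethylsilane; 8 tert-butyl prop-2-enoate (tert-butyl acrylate)
Product: 9 tert-butyl (2E)-3-{(2S)-2-[(2S)-1-(tert-butyldimethylsilyloxy)propan-2-yl]-2,3-dihydro-1-benzofuran-5-yl}prop-2-enoate
Conditions: Pd(OAc)2 (5 mol %), P(o-tol)3 (12 mol %), Et3N, DMF, 100 °C
Reagents that add atoms: none
Why: Mizoroki-Heck reaction, in which zerovalent palladium formed in the flask inserts into C5-Br, adds syn to the free terminus of the acrylate and leaves by syn beta-hydride elimination to give the E-cinnamate, run at this stage so that the sturdy silyl ether rather than the later phenolic ester meets the hot amine.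

Step 6
Reactants: 9 tert-butyl (2E)-3-{(2S)-2-[(2S)-1-(tert-butyldimethylsilyloxy)propan-2-yl]-2,3-dihydro-1-benzofuran-5-yl}prop-2-enoate
Product: 10 tert-butyl (2E)-3-{(2S)-2-[(2S)-1-hydroxypropan-2-yl]-2,3-dihydro-1-benzofuran-5-yl}prop-2-enoate
Conditions: TBAF, THF, 0 °C to rt
Reagents that add atoms: none
Why: Fluoride-induced desilylation, driven by the strong Si-F bond, frees the primary alcohol while the tert-butyl cinnamate and both stereocentres do not respond to TBAF at this temperature.

Step 7
Reactants: 10 tert-butyl (2E)-3-{(2S)-2-[(2S)-1-hydroxypropan-2-yl]-2,3-dihydro-1-benzofuran-5-yl}prop-2-enoate; 11 (2E)-3-(4-hydroxyphenyl)prop-2-enoic acid (p-coumaric acid)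
Product: 12 tert-butyl (2E)-3-[(2S)-2-{(2S)-1-[(2E)-3-(4-hydroxyphenyl)prop-2-enoyloxy]propan-2-yl}-2,3-dihydro-1-benzofuran-5-yl]prop-2-enoate
Conditions: PPh3, DIAD, THF, 0 °C to rt
Reagents that add atoms: none
Why: Mitsunobu esterification, in which the alcohol is activated as its alkoxyphosphonium salt and displaced at C2' by the carboxylate of 11, whose acid group is about five pKa units stronger than its phenol and so supplies the only nucleophile while 11 is in slight excess, leaving C1' one atom away untouched.

Step 8
Reactants: 12 tert-butyl (2E)-3-[(2S)-2-{(2S)-1-[(2E)-3-(4-hydroxyphenyl)prop-2-enoyloxy]propan-2-yl}-2,3-dihydro-1-benzofuran-5-yl]prop-2-enoate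
Product: 13 (2E)-3-[(2S)-2-{(2S)-1-[(2E)-3-(4-hydroxyphenyl)prop-2-enoyloxy]propan-2-yl}-2,3-dihydro-1-benzofuran-5-yl]prop-2-enoic acid (CNP0224846.1)
Conditions: TFA, CH2Cl2, 0 °C to rt
Reagents that add atoms: none
Why: Acidolysis of the tert-butyl ester (E1 loss of the tert-butyl cation as isobutene) unmasks the acrylic acid, whereas the primary alkyl coumarate, the phenol, the ring aryl alkyl ether and both E alkenes are stable to TFA at room temperature.

Compound list
1 | (2S)-3-bromo-2-methylpropan-1-ol | C[C@@H](CO)CBr | starting material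
2 | [(2S)-3-bromo-2-methylpropoxy](tert-butyl)dimethylsilane | C[C@@H](CO[Si](C)(C)C(C)(C)C)CBr | intermediate
3 | 5-bromo-2-hydroxybenzaldehyde | O=Cc1cc(Br)ccc1O | starting material
4 | 5-bromo-2-{[(2R)-3-(tert-butyldimethylsilyloxy)-2-methylpropyl]oxy}benzaldehyde | C[C@@H](CO[Si](C)(C)C(C)(C)C)COc1ccc(Br)cc1C=O | intermediate
5 | N'-[(E)-(5-bromo-2-{[(2R)-3-(tert-butyldimethylsilyloxy)-2-methylpropyl]oxy}phenyl)methylidene]-4-methylbenzenesulfonohydrazide | C[C@@H](CO[Si](C)(C)C(C)(C)C)COc1ccc(Br)cc1/C=N/NS(=O)(=O)c1ccc(C)cc1 | intermediate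
6 | 4-bromo-2-(diazomethyl)-1-{[(2R)-3-(tert-butyldimethylsilyloxy)-2-methylpropyl]oxy}benzene | C[C@@H](CO[Si](C)(C)C(C)(C)C)COc1ccc(Br)cc1C=[N+]=[N-] | intermediate
7 | tert-butyl{(2S)-2-[(2S)-5-bromo-2,3-dihydro-1-benzofuran-2-yl]propoxy}dimethylsilane | C[C@@H](CO[Si](C)(C)C(C)(C)C)[C@@H]1Cc2cc(Br)ccc2O1 | intermediate
8 | tert-butyl prop-2-enoate | C=CC(=O)OC(C)(C)C | starting material
9 | tert-butyl (2E)-3-{(2S)-2-[(2S)-1-(tert-butyldimethylsilyloxy)propan-2-yl]-2,3-dihydro-1-benzofuran-5-yl}prop-2-enoate | C[C@@H](CO[Si](C)(C)C(C)(C)C)[C@@H]1Cc2cc(/C=C/C(=O)OC(C)(C)C)ccc2O1 | intermediate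
10 | tert-butyl (2E)-3-{(2S)-2-[(2S)-1-hydroxypropan-2-yl]-2,3-dihydro-1-benzofuran-5-yl}prop-2-enoate | C[C@@H](CO)[C@@H]1Cc2cc(/C=C/C(=O)OC(C)(C)C)ccc2O1 | intermediate
11 | (2E)-3-(4-hydroxyphenyl)prop-2-enoic acid | OC(=O)/C=C/c1ccc(O)cc1 | starting material
12 | tert-butyl (2E)-3-[(2S)-2-{(2S)-1-[(2E)-3-(4-hydroxyphenyl)prop-2-enoyloxy]propan-2-yl}-2,3-dihydro-1-benzofuran-5-yl]prop-2-enoate | C[C@@H](COC(=O)/C=C/c1ccc(O)cc1)[C@@H]1Cc2cc(/C=C/C(=O)OC(C)(C)C)ccc2O1 | intermediate
13 | (2E)-3-[(2S)-2-{(2S)-1-[(2E)-3-(4-hydroxyphenyl)prop-2-enoyloxy]propan-2-yl}-2,3-dihydro-1-benzofuran-5-yl]prop-2-enoic acid | C[C@@H](COC(=O)/C=C/c1ccc(O)cc1)[C@@H]1Cc2cc(/C=C/C(=O)O)ccc2O1 | target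

Total step count: 8. Longest linear sequence: 8 steps (1 to 13).

Steps most likely to fail

1. Step 4.
- What may go wrong: hydrogen abstraction from an aryloxy-CH2 group flanked by a branched carbon may be too slow, so that azine formation, carbene dimerisation or capture of the diazo compound by sulfinate overtakes ring closure. A mismatched pairing of catalyst pocket and C1' may also erode the facial selectivity at C2.
- Fallback (from 2, back at 7): it keeps the C3-C2 bond but replaces the donor carbene with a donor/acceptor dirhodium carbene that carries a traceless ester on C3. Concerted insertion of this carbene class into ether CH2 groups, giving cis-2-substituted 2,3-dihydrobenzofuran-3-carboxylates, is established.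
- Purchased methyl 2-(5-bromo-2-hydroxyphenyl)acetate (COC(=O)Cc1cc(Br)ccc1O) is alkylated with 2 (K2CO3, DMF) to methyl 2-(5-bromo-2-{[(2R)-3-(tert-butyldimethylsilyloxy)-2-methylpropyl]oxy}phenyl)acetate F1.
- Diazo transfer (p-ABSA, DBU, MeCN) gives methyl 2-(5-bromo-2-{[(2R)-3-(tert-butyldimethylsilyloxy)-2-methylpropyl]oxy}phenyl)-2-diazoacetate F2.
- Rh2(R-PTTL)4, or its mirror image if that one matches C1', in toluene at low temperature should give methyl (2R,3R)-5-bromo-2-[(2S)-1-(tert-butyldimethylsilyloxy)propan-2-yl]-2,3-dihydro-1-benzofuran-3-carboxylate F3. Its C2 has the same geometry as in 7; the label differs because C3 now outranks C1'.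
- Saponification (LiOH, aqueous THF) gives (2R)-5-bromo-2-[(2S)-1-(tert-butyldimethylsilyloxy)propan-2-yl]-2,3-dihydro-1-benzofuran-3-carboxylic acid F4. C3 is left open there because it is erased next.
- Photoredox hydrodecarboxylation (9-mesityl-10-phenylacridinium tetrafluoroborate, (PhS)2, i-Pr2NEt, trifluoroethanol, blue light) returns C3 to a CH2 group and gives 7.

2. Step 7.
- What may go wrong: the phenol of 11 may compete with the carboxylate for the alkoxyphosphonium salt. Displacement at the beta-branched C2' may also be slow enough for the acid to be diverted by acylation of the reduced azo reagent.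
- Fallback (from 10 and 11, back at 12): the ester is made by acyl transfer instead of alkyl transfer.
- 11 is acetylated (Ac2O, pyridine) to (2E)-3-(4-acetoxyphenyl)prop-2-enoic acid F5.
- Steglich esterification of 10 with it (EDC, DMAP, CH2Cl2) gives tert-butyl (2E)-3-[(2S)-2-{(2S)-1-[(2E)-3-(4-acetoxyphenyl)prop-2-enoyloxy]propan-2-yl}-2,3-dihydro-1-benzofuran-5-yl]prop-2-enoate F6.
- Aminolysis with pyrrolidine (CH2Cl2, 0 °C) removes only the far more reactive aryl acetate and gives 12.

3. Step 5.
- What may go wrong: oxidative addition into the electron-rich C5-Br bond (para to O1) may be sluggish, and the catalyst may decay to palladium black before conversion is complete.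
- Fallback (from 7, back at 9): C5 is made the nucleophile.
- Bromine-lithium exchange (n-BuLi, THF, -78 °C) and quenching with DMF give (2S)-2-[(2S)-1-(tert-butyldimethylsilyloxy)propan-2-yl]-2,3-dihydro-1-benzofuran-5-carbaldehyde F7.
- A Horner-Wadsworth-Emmons reaction with tert-butyl diethylphosphonoacetate (LiCl, DBU, MeCN) gives the E-enoate 9.

Further compounds
F1 | step 4 | methyl 2-(5-bromo-2-{[(2R)-3-(tert-butyldimethylsilyloxy)-2-methylpropyl]oxy}phenyl)acetate | C[C@@H](CO[Si](C)(C)C(C)(C)C)COc1ccc(Br)cc1CC(=O)OC
F2 | step 4 | methyl 2-(5-bromo-2-{[(2R)-3-(tert-butyldimethylsilyloxy)-2-methylpropyl]oxy}phenyl)-2-diazoacetate | C[C@@H](CO[Si](C)(C)C(C)(C)C)COc1ccc(Br)cc1C(=[N+]=[N-])C(=O)OC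
F3 | step 4 | methyl (2R,3R)-5-bromo-2-[(2S)-1-(tert-butyldimethylsilyloxy)propan-2-yl]-2,3-dihydro-1-benzofuran-3-carboxylate | C[C@@H](CO[Si](C)(C)C(C)(C)C)[C@@H]1[C@H](C(=O)OC)c2cc(Br)ccc2O1
F4 | step 4 | (2R)-5-bromo-2-[(2S)-1-(tert-butyldimethylsilyloxy)propan-2-yl]-2,3-dihydro-1-benzofuran-3-carboxylic acid (C3 epimers) | C[C@@H](CO[Si](C)(C)C(C)(C)C)[C@@H]1C(C(=O)O)c2cc(Br)ccc2O1
F5 | step 7 | (2E)-3-(4-acetoxyphenyl)prop-2-enoic acid | CC(=O)Oc1ccc(/C=C/C(=O)O)cc1
F6 | step 7 | tert-butyl (2E)-3-[(2S)-2-{(2S)-1-[(2E)-3-(4-acetoxyphenyl)prop-2-enoyloxy]propan-2-yl}-2,3-dihydro-1-benzofuran-5-yl]prop-2-enoate | C[C@@H](COC(=O)/C=C/c1ccc(OC(C)=O)cc1)[C@@H]1Cc2cc(/C=C/C(=O)OC(C)(C)C)ccc2O1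
F7 | step 5 | (2S)-2-[(2S)-1-(tert-butyldimethylsilyloxy)propan-2-yl]-2,3-dihydro-1-benzofuran-5-carbaldehyde | C[C@@H](CO[Si](C)(C)C(C)(C)C)[C@@H]1Cc2cc(C=O)ccc2O1
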